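**Retrosynthetic overview**

- Ring A is numbered C1 (butanoyl), C2, C3 (quaternary, methyl and prenyl), C4, C5 (CH2Ar), C6. The route rests on C3 lying between the carbonyl carbons C2 and C4: with C1 excised and C5/C6 read as CH2, ring A shrinks to achiral 2-methyl-2-prenylcyclopentane-1,3-dione, whose two carbonyls are enantiotopic.
- Key disconnection: C1–C2 and C1–C6. A desymmetrising one-carbon ring expansion of that dione with 1-diazopentan-2-one under a chiral scandium Lewis acid builds ring A and fixes C3 in one operation.
- C6 oxygen: C1=C6 alkylidene diketone (selenoxide elimination), nucleophilic epoxide, then zerovalent-palladium isomerisation. The C4 ketone is held as an alcohol meanwhile, because a C4 carbonyl would make C5–H vinylogously acidic and block oxygen attack at C6.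
- Last bond C5–CH2: ortho-quinone methide alkylation of the ring A trione by an aromatic Mannich base, made regiodefined from symmetric 2,6-dihydroxy-4-methoxybenzaldehyde.
- Ring order: the cyclopentanedione is bought and enlarged to ring A; the aromatic ring is bought.

Key step: step 3

**Assumptions**

- CIP descriptors refer to the tautomer drawn in each SMILES; the spatial arrangement at C3 is the same from the key-step product to the target.
- The sense of induction of the scandium catalyst must be found by experiment; the ligand antipode (from L- or D-pipecolic acid) that gives the C3 configuration drawn is the one used.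
- The transient centres at C4 (carbinol) and at C1/C6 (selenide, epoxide) are carried as diastereomer mixtures, since all are cleared by step 8.

**Route**

Step 1
Reactants: 1 2-methylcyclopentane-1,3-dione; 2 1-bromo-3-methylbut-2-ene
Product: 3 2-methyl-2-(3-methylbut-2-en-1-yl)cyclopentane-1,3-dione (achiral)
Conditions: 1 M aq NaOH (1.0 equiv), Bu4NI (cat.), rt
Reagents that add atoms: none
Why: SN2 C-alkylation of the cyclic 1,3-dione enolate by the allylic bromide in water, where hydrogen bonding at the enolate oxygens favours C- over O-attack; the product has two enantiotopic carbonyls.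

Step 2
Reactants: 4 butanoyl chloride
Product: 6 1-diazopentan-2-one, via silyl diazoketone 5 (not isolated)
Conditions: Me3SiCHN2 (2.1 equiv), THF–MeCN 1:1, 0 °C to rt; aqueous work-up, SiO2
Reagents that add atoms: trimethylsilyldiazomethane, C[Si](C)(C)C=[N+]=[N-]
Why: Acylation of trimethylsilyldiazomethane by the acid chloride (Arndt–Eistert-type diazoketone synthesis), the second equivalent taking up HCl and the labile C–Si bond of 5 being cleaved on work-up.

Step 3
Reactants: 3 2-methyl-2-(3-methylbut-2-en-1-yl)cyclopentane-1,3-dione; 6 1-diazopentan-2-one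
Product: 8 (2S)-4-butanoyl-3-hydroxy-2-methyl-2-(3-methylbut-2-en-1-yl)cyclohex-3-en-1-one (enol form of the 4-butanoyl-1,3-dione), via diazonium alkoxide 7 (not isolated)
Conditions: Sc(OTf)3 (10 mol %), chiral N,N'-dioxide ligand PiPr2 (the antipode that gives (2S)-8; from pipecolic acid and 2,6-diisopropylaniline, 1,3-propylene linker; 11 mol %), 4 Å MS, CH2Cl2, −20 °C, 6 (1.1 equiv) added slowly; aq citric acid work-up
Reagents that add atoms: none
Why: Proposed new method: Sc(OTf)3 (trivalent scandium) held in the chiral N,N'-dioxide ligand coordinates one ring carbonyl of 3, the diazo carbon of 6 attacks it to give diazonium alkoxide 7, and the ring CH2 anti to the leaving N2 shifts from the carbinol carbon to the diazo carbon, so C1–C2 comes from the addition and C1–C6 from the 1,2-shift. The closest known reactions are chiral Sc(OTf)3-catalysed Tiffeneau–Demjanov-type ring expansions and homologations of ketones with α-diazo esters or diazoalkanes, and Lewis-acid-promoted Roskamp-type additions of α-diazo ketones to carbonyl groups that give 1,3-diketones; their combination on a prochiral 1,3-dione is untested. Ring A is closed by one-carbon enlargement of the existing five-membered ring (a 1,2-alkyl shift, not a cyclisation of a chain). C3 is not touched: its configuration follows from which enantiotopic carbonyl reacts, and the ligand decides this because its preferred carbonyl face lies anti to the larger prenyl group on only one of the two carbonyls. The step needs carbonyl-group selectivity, CH2 rather than quaternary-carbon migration, shift rather than epoxide formation or retro-Claisen opening, and a single insertion; the acyl-bearing quaternary carbon is an electron-poor and hindered migrating group, the scandium-bound alkoxide favours the shift, and the product enolises to an acyl-enol whose remaining C4 ketone sits in a less strained, less electrophilic six-membered ring.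

Step 4
Reactants: 8 (2S)-4-butanoyl-3-hydroxy-2-methyl-2-(3-methylbut-2-en-1-yl)cyclohex-3-en-1-one
Product: 9 (6R)-2-butanoyl-5-hydroxy-6-methyl-6-(3-methylbut-2-en-1-yl)cyclohexan-1-one (enol form; ring A C4 carbinol as both epimers)
Conditions: NaBH4 (2 equiv), EtOH, −20 to 0 °C; pH 4 work-up
Reagents that add atoms: none
Why: Chemoselective borohydride reduction, in which the acidic acyl-enol is converted into its inert sodium enolate and hydride attacks only the isolated C4 ketone; the carbinol centre is not controlled and is cleared in step 7.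

Step 5
Reactants: 9 (6R)-2-butanoyl-5-hydroxy-6-methyl-6-(3-methylbut-2-en-1-yl)cyclohexan-1-one
Product: 10 (6R)-2-butanoyl-5-hydroxy-6-methyl-6-(3-methylbut-2-en-1-yl)-2-(phenylselanyl)cyclohexan-1-one (diastereomer mixture)
Conditions: NaH (1.0 equiv), THF, 0 °C; PhSeCl (1.0 equiv), −78 °C
Reagents that add atoms: benzeneselenenyl chloride, Cl[Se]c1ccccc1
Why: α-Selenenylation of a β-diketone enolate at C1, the only doubly activated carbon; the preformed enolate should take up PhSeCl at −78 °C far faster than the prenyl alkene does.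

Step 6
Reactants: 10 (6R)-2-butanoyl-5-hydroxy-6-methyl-6-(3-methylbut-2-en-1-yl)-2-(phenylselanyl)cyclohexan-1-one
Product: 13 (3R)-1-butanoyl-4-hydroxy-3-methyl-3-(3-methylbut-2-en-1-yl)-7-oxabicyclo[4.1.0]heptan-2-one (diastereomer mixture), via selenoxide 11 (not isolated), via alkylidene diketone 12 (not isolated)
Conditions: mCPBA (1.0 equiv), CH2Cl2, −78 °C; then tBuOOH (3 equiv), K2CO3, −78 to 0 °C
Reagents that add atoms: tert-butyl hydroperoxide, CC(C)(C)OO
Why: Selenide oxidation and selenoxide syn-elimination (only C6–H is available) give the C1=C6 alkylidene 1,3-diketone 12, which is trapped as it forms by tert-butylperoxide anion in a Weitz–Scheffer nucleophilic epoxidation; the electron-rich prenyl alkene does not react with a nucleophilic oxidant, and tBuOOH with base avoids the peroxyseleninic acid that H2O2 would generate.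

Step 7
Reactants: 13 (3R)-1-butanoyl-4-hydroxy-3-methyl-3-(3-methylbut-2-en-1-yl)-7-oxabicyclo[4.1.0]heptan-2-one
Product: 14 (3R)-1-butanoyl-3-methyl-3-(3-methylbut-2-en-1-yl)-7-oxabicyclo[4.1.0]heptane-2,4-dione (epoxide diastereomers)
Conditions: Dess–Martin periodinane, CH2Cl2, 0 °C to rt
Reagents that add atoms: none
Why: Dess–Martin oxidation of the hindered secondary alcohol back to the C4 ketone at a stage where the molecule has no enol to interfere; the epoxide and the prenyl group are inert to the periodinane.

Step 8
Reactants: 14 (3R)-1-butanoyl-3-methyl-3-(3-methylbut-2-en-1-yl)-7-oxabicyclo[4.1.0]heptane-2,4-dione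
Product: 15 (4R)-2-butanoyl-3,5-dihydroxy-4-methyl-4-(3-methylbut-2-en-1-yl)cyclohexa-2,5-dien-1-one (enol form of the ring A trione)
Conditions: Pd(PPh3)4 (5 mol %), Ph2PCH2CH2PPh2 (5 mol %), toluene, 80 °C
Reagents that add atoms: none
Why: Zerovalent-palladium-catalysed isomerisation of an α,β-epoxy ketone to a 1,3-diketone: palladium opens the C1–O bond at the carbon flanked by two carbonyls, β-hydride elimination at the C6 alkoxide forms the C6 ketone and the hydride returns to the enolate, after which the triketone enolises and the transient centres at C1 and C6 vanish while C3 is untouched.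

Step 9
Reactants: 16 2,4,6-trihydroxybenzaldehyde
Product: 17 2,6-dihydroxy-4-methoxybenzaldehyde
Conditions: MeI (1.0 equiv), K2CO3 (1.0 equiv), acetone, rt
Reagents that add atoms: iodomethane, CI
Why: Williamson methylation of the 4-OH, the only hydroxyl not hydrogen-bonded to the aldehyde and the most acidic one (para to CHO), using one equivalent each of base and MeI.

Step 10
Reactants: 17 2,6-dihydroxy-4-methoxybenzaldehyde; 4 butanoyl chloride
Product: 18 3-butanoyl-2,6-dihydroxy-4-methoxybenzaldehyde
Conditions: AlCl3 (3.5 equiv), CH2Cl2–PhNO2, 0 °C to rt; dilute HCl work-up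
Reagents that add atoms: none
Why: Friedel–Crafts acylation of the still electron-rich ring ortho to a free hydroxyl; the open positions C3 and C5 are equivalent by symmetry, so only one regioisomer can form, and the low temperature should keep the methyl ether intact.

Step 11
Reactants: 18 3-butanoyl-2,6-dihydroxy-4-methoxybenzaldehyde
Product: 20 1-{3-[(dimethylamino)methyl]-2,4-dihydroxy-6-methoxyphenyl}butan-1-one, via iminium ion 19 (not isolated)
Conditions: Me2NH (2 M in THF), AcOH, NaBH(OAc)3, ClCH2CH2Cl, rt
Reagents that add atoms: dimethylamine, CNC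
Why: Reductive amination (iminium formation, then hydride delivery), selective for the aldehyde over the hindered, chelated aryl ketone; it places the aminomethyl carbon between the two hydroxyls without any regiochemical choice.

Step 12
Reactants: 15 (4R)-2-butanoyl-3,5-dihydroxy-4-methyl-4-(3-methylbut-2-en-1-yl)cyclohexa-2,5-dien-1-one; 20 1-{3-[(dimethylamino)methyl]-2,4-dihydroxy-6-methoxyphenyl}butan-1-one
Product: 22 (4R)-2-butanoyl-6-[(3-butanoyl-2,6-dihydroxy-4-methoxyphenyl)methyl]-3,5-dihydroxy-4-methyl-4-(3-methylbut-2-en-1-yl)cyclohexa-2,5-dien-1-one (CNP0285707.1), via ortho-quinone methide 21 (not isolated)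
Conditions: toluene, 90 °C, argon sweep; aq citric acid wash
Reagents that add atoms: none
Why: Mannich-base alkylation of a 1,3-dicarbonyl compound: the acidic trione protonates the amine, loss of Me2NH gives ortho-quinone methide 21, and C5 of 15, its only nucleophilic carbon, adds in a Michael reaction to form the C5–CH2 bond without touching C3.

**Compound list**

1 | 2-methylcyclopentane-1,3-dione | CC1C(=O)CCC1=O | starting material
2 | 1-bromo-3-methylbut-2-ene | CC(C)=CCBr | starting material
3 | 2-methyl-2-(3-methylbut-2-en-1-yl)cyclopentane-1,3-dione (achiral, prochiral) | CC1(CC=C(C)C)C(=O)CCC1=O | intermediate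
4 | butanoyl chloride | CCCC(=O)Cl | starting material
5 | 1-diazo-1-(trimethylsilyl)pentan-2-one (not isolated) | CCCC(=O)C(=[N+]=[N-])[Si](C)(C)C | intermediate
6 | 1-diazopentan-2-one | CCCC(=O)C=[N+]=[N-] | intermediate
7 | diazonium alkoxide adduct of 3 and 6 (scandium-bound in the flask, drawn as zwitterion; carbinol and diazonium-bearing centres not defined; not isolated) | CCCC(=O)C([N+]#N)C1([O-])[C@](C)(CC=C(C)C)C(=O)CC1 | intermediate
8 | (2S)-4-butanoyl-3-hydroxy-2-methyl-2-(3-methylbut-2-en-1-yl)cyclohex-3-en-1-one (enol of 4-butanoyl-2-methyl-2-prenylcyclohexane-1,3-dione) | CCCC(=O)C1=C(O)[C@](C)(CC=C(C)C)C(=O)CC1 | intermediate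
9 | (6R)-2-butanoyl-5-hydroxy-6-methyl-6-(3-methylbut-2-en-1-yl)cyclohexan-1-one, enol form, both C5 epimers | CCCC(=O)C1=C(O)[C@](C)(CC=C(C)C)C(O)CC1 | intermediate
10 | (6R)-2-butanoyl-5-hydroxy-6-methyl-6-(3-methylbut-2-en-1-yl)-2-(phenylselanyl)cyclohexan-1-one, mixture at C2 and C5 | CCCC(=O)C1([Se]c2ccccc2)C(=O)[C@](C)(CC=C(C)C)C(O)CC1 | intermediate
11 | (6R)-2-(benzeneseleninyl)-2-butanoyl-5-hydroxy-6-methyl-6-(3-methylbut-2-en-1-yl)cyclohexan-1-one (not isolated) | CCCC(=O)C1([Se](=O)c2ccccc2)C(=O)[C@](C)(CC=C(C)C)C(O)CC1 | intermediate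
12 | (6R)-2-butanoyl-5-hydroxy-6-methyl-6-(3-methylbut-2-en-1-yl)cyclohex-2-en-1-one, C5 epimers (not isolated) | CCCC(=O)C1=CCC(O)[C@@](C)(CC=C(C)C)C1=O | intermediate
13 | (3R)-1-butanoyl-4-hydroxy-3-methyl-3-(3-methylbut-2-en-1-yl)-7-oxabicyclo[4.1.0]heptan-2-one, mixture at C1/C6 and C4 | CCCC(=O)C12OC1CC(O)[C@@](C)(CC=C(C)C)C2=O | intermediate
14 | (3R)-1-butanoyl-3-methyl-3-(3-methylbut-2-en-1-yl)-7-oxabicyclo[4.1.0]heptane-2,4-dione, epoxide diastereomers | CCCC(=O)C12OC1CC(=O)[C@@](C)(CC=C(C)C)C2=O | intermediate
15 | (4R)-2-butanoyl-3,5-dihydroxy-4-methyl-4-(3-methylbut-2-en-1-yl)cyclohexa-2,5-dien-1-one | CCCC(=O)C1=C(O)[C@](C)(CC=C(C)C)C(O)=CC1=O | intermediate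
16 | 2,4,6-trihydroxybenzaldehyde | O=Cc1c(O)cc(O)cc1O | starting material
17 | 2,6-dihydroxy-4-methoxybenzaldehyde | COc1cc(O)c(C=O)c(O)c1 | intermediate
18 | 3-butanoyl-2,6-dihydroxy-4-methoxybenzaldehyde | CCCC(=O)c1c(OC)cc(O)c(C=O)c1O | intermediate
19 | N-[(3-butanoyl-2,6-dihydroxy-4-methoxyphenyl)methylidene]-N-methylmethanaminium (not isolated) | CCCC(=O)c1c(OC)cc(O)c(C=[N+](C)C)c1O | intermediate
20 | 1-{3-[(dimethylamino)methyl]-2,4-dihydroxy-6-methoxyphenyl}butan-1-one | CCCC(=O)c1c(OC)cc(O)c(CN(C)C)c1O | intermediate
21 | 4-butanoyl-3-hydroxy-5-methoxy-2-methylidenecyclohexa-3,5-dien-1-one (ortho-quinone methide, not isolated) | C=C1C(=O)C=C(OC)C(C(=O)CCC)=C1O | intermediate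
22 | (4R)-2-butanoyl-6-[(3-butanoyl-2,6-dihydroxy-4-methoxyphenyl)methyl]-3,5-dihydroxy-4-methyl-4-(3-methylbut-2-en-1-yl)cyclohexa-2,5-dien-1-one | CCCC(=O)C1=C(O)[C@](C)(CC=C(C)C)C(O)=C(Cc2c(O)cc(OC)c(C(=O)CCC)c2O)C1=O | target

**Step count**

Total: 12 steps. Longest linear sequence: 8 steps (1, 3, 4, 5, 6, 7, 8, 12).

**Steps most likely to fail**

Step 3 (proposed new method). Possible failures:
- poor discrimination of the two carbonyls, giving low enantiomeric purity;
- catalyst arrest by the chelating acyl-enol product;
- retro-Claisen opening of the diazonium alkoxide, or epoxide formation, in place of the shift;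
- a second insertion at C4, or acid-induced loss of the diazoketone.

Fallback by known chemistry, setting out from 3 and returning at 9:
- CBS reduction of one carbonyl of 3 (B-methyl oxazaborolidine from diphenylprolinol, the antipode that gives the enantiomer of the known baker's-yeast product; catecholborane, toluene, −60 °C) should give (2R,3R)-3-hydroxy-2-methyl-2-(3-methylbut-2-en-1-yl)cyclopentan-1-one F1.
- TBSCl/imidazole gives (2R,3R)-3-[(tert-butyldimethylsilyl)oxy]-2-methyl-2-(3-methylbut-2-en-1-yl)cyclopentan-1-one F2.
- Trimethylsilyldiazomethane with BF3·OEt2 (CH2Cl2, −78 °C) homologates the ketone with migration of the ring CH2 to the α-silyl ketone (2R,3R)-3-[(tert-butyldimethylsilyl)oxy]-2-methyl-2-(3-methylbut-2-en-1-yl)-6-(trimethylsilyl)cyclohexan-1-one F3.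
- F3 loses silicon on acidic work-up to give (2R,3R)-3-[(tert-butyldimethylsilyl)oxy]-2-methyl-2-(3-methylbut-2-en-1-yl)cyclohexan-1-one F4.
- LiN(SiMe3)2 then 1-butanoylbenzotriazole C-acylates the only enolisable α-carbon to give (5R,6R)-2-butanoyl-5-[(tert-butyldimethylsilyl)oxy]-6-methyl-6-(3-methylbut-2-en-1-yl)cyclohexan-1-one F5.
- HF·pyridine removes the silyl ether and the route is rejoined at 9, here as a single C4 epimer.

Step 8. Possible failures:
- retro-aldol opening of the ring across C5–C6 at the palladium alkoxide;
- elimination from C5 that opens the epoxide the wrong way and leaves oxygen on C1;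
- thermal decay of the non-enolisable tricarbonyl 14.

Fallback, setting out from 13 (before step 7) and returning at 15:
- SmI2 (THF–MeOH, −78 °C) cleaves the C1–O bond reductively, as known for α,β-epoxy ketones, to (6R)-2-butanoyl-3,5-dihydroxy-6-methyl-6-(3-methylbut-2-en-1-yl)cyclohexan-1-one F6.
- IBX (DMSO, rt) oxidises both carbinols and gives 15. This replaces the redox-neutral isomerisation by reduction followed by oxidation.

Step 12. Possible failures:
- exchange of the methylene bridge by retro-Michael cleavage and re-addition, or aminomethyl transfer to 15, leading to symmetric dimers;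
- self-condensation of the quinone methide;
- cyclodehydration of the product to a xanthene.

Fallback, setting out from 15 and 18 and returning at 22:
- Organocatalytic reductive alkylation: L-proline (cat.) and diethyl 2,6-dimethyl-1,4-dihydropyridine-3,5-dicarboxylate (Hantzsch ester) in CH2Cl2 at rt.
- Knoevenagel condensation should give 2-butanoyl-6-[(3-butanoyl-2,6-dihydroxy-4-methoxyphenyl)methylidene]-3-hydroxy-4-methyl-4-(3-methylbut-2-en-1-yl)cyclohex-2-ene-1,5-dione F7 (not isolated).
- F7 is reduced in the flask by hydride transfer to 22, so no amine and no heating are involved.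

**Further compounds**

F1 | step 3 | (2R,3R)-3-hydroxy-2-methyl-2-(3-methylbut-2-en-1-yl)cyclopentan-1-one | O=C1CC[C@@H](O)[C@@]1(C)CC=C(C)C
F2 | step 3 | (2R,3R)-3-[(tert-butyldimethylsilyl)oxy]-2-methyl-2-(3-methylbut-2-en-1-yl)cyclopentan-1-one | O=C1CC[C@@H](O[Si](C)(C)C(C)(C)C)[C@@]1(C)CC=C(C)C
F3 | step 3 | (2R,3R)-3-[(tert-butyldimethylsilyl)oxy]-2-methyl-2-(3-methylbut-2-en-1-yl)-6-(trimethylsilyl)cyclohexan-1-one, C6 epimers | O=C1C([Si](C)(C)C)CC[C@@H](O[Si](C)(C)C(C)(C)C)[C@@]1(C)CC=C(C)C
F4 | step 3 | (2R,3R)-3-[(tert-butyldimethylsilyl)oxy]-2-methyl-2-(3-methylbut-2-en-1-yl)cyclohexan-1-one | O=C1CCC[C@@H](O[Si](C)(C)C(C)(C)C)[C@@]1(C)CC=C(C)C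
F5 | step 3 | (5R,6R)-2-butanoyl-5-[(tert-butyldimethylsilyl)oxy]-6-methyl-6-(3-methylbut-2-en-1-yl)cyclohexan-1-one, enol form | CCCC(=O)C1=C(O)[C@](C)(CC=C(C)C)[C@H](O[Si](C)(C)C(C)(C)C)CC1
F6 | step 8 | (6R)-2-butanoyl-3,5-dihydroxy-6-methyl-6-(3-methylbut-2-en-1-yl)cyclohexan-1-one, enol form, carbinol epimers | CCCC(=O)C1=C(O)[C@](C)(CC=C(C)C)C(O)CC1O
F7 | step 12 | 2-butanoyl-6-[(3-butanoyl-2,6-dihydroxy-4-methoxyphenyl)methylidene]-3-hydroxy-4-methyl-4-(3-methylbut-2-en-1-yl)cyclohex-2-ene-1,5-dione, C4 configuration as in 15, alkene geometry not defined | CCCC(=O)C1=C(O)[C@](C)(CC=C(C)C)C(=O)C(=Cc2c(O)cc(OC)c(C(=O)CCC)c2O)C1=O
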